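**Plan**

1. Retrosynthesis cuts three ester C–O bonds first: the aryl ester to the terminal (S)-3-oxybutanoate, the ester at the arylpropyl carbinol, and the ester inside the side-chain acid between the 3-oxybutanoate and the 3,4-dihydroxybutanoyl unit.
2. The last cut removes the aryl C6–CH2 bond together with a temporary lactone C(=O)–O bond, leading back to 2,4-bis(benzyloxy)benzoic acid and (R)-propylene oxide.
3. The enabling feature: on the benzene ring (ring A), C6 is the only C–H ortho to the C1 carboxyl because C2 carries oxygen, and the C6 substituent CH2–CH(CH3)–O is (R)-propylene oxide opened at its CH2. Carboxyl and carbinol oxygen can therefore close a six-membered lactone (ring B) fused to ring A.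
4. Forward: benzylate and saponify; C–H alkylation with lactonisation (the only ring formed, reopened in the next step); lactone opening to the allyl ester; acylation of the carbinol with the preassembled chain acid; deallylation; Mitsunobu esterification; global hydrogenolysis.
5. All four stereocenters come from the chiral pool: the arylpropyl carbinol (R) from (R)-propylene oxide; the inner 3-oxybutanoate (R) from (R)-3-hydroxybutanoic acid with retention; the terminal 3-oxybutanoate (S) from the same acid by Mitsunobu inversion; the diol carbon (R) from dimethyl (R)-malate.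

Key step: step 3

Remark: the four chiral feedstocks (4, 9, 13) and acid 1 are taken to be commercial, the chiral ones as single enantiomers. Saponification and allylation of the lactone are run in one pot so that the hydroxy acid is never set free.

**Route**

Step 1
Reactants: 1 2,4-dihydroxybenzoic acid
Product: 2 benzyl 2,4-bis(benzyloxy)benzoate
Conditions: BnBr (3.5 equiv), K2CO3, DMF, 60 °C
Reagents that add atoms: benzyl bromide, BrCc1ccccc1
Why: Williamson etherification of both phenols and SN2 O-alkylation of the carboxylate by benzyl bromide under K2CO3 in DMF should benzylate all three acidic oxygens.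

Step 2
Reactants: 2 benzyl 2,4-bis(benzyloxy)benzoate
Product: 3 2,4-bis(benzyloxy)benzoic acid
Conditions: KOH, THF/MeOH/H2O, 65 °C; then aq. HCl
Reagents that add atoms: potassium hydroxide, [K+].[OH-]
Why: Saponification (acyl substitution by hydroxide) cleaves only the benzyl ester, because aryl benzyl ethers are inert to aqueous base.

Step 3
Reactants: 3 2,4-bis(benzyloxy)benzoic acid; 4 (R)-propylene oxide
Product: 6 (3R)-6,8-bis(benzyloxy)-3-methylisochroman-1-one, via ring-opened hydroxy acid 5 (not isolated)
Conditions: Pd(OAc)2 (5 mol %), N-acetyl-L-tert-leucine (10 mol %), KOAc (1 equiv), 4 (3 equiv), 1,1,1,3,3,3-hexafluoropropan-2-ol, sealed tube, 60 °C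
Reagents that add atoms: none
Why: The potassium carboxylate of 3 binds divalent palladium and, with the N-acetyl amino acid ligand acting as internal base, the C6–H bond is cleaved by concerted metalation–deprotonation to give a five-membered aryl palladacycle. The aryl–palladium bond then attacks the potassium-activated epoxide at its unsubstituted CH2 in a redox-neutral SN2-type opening, which forms the C6–CH2 bond and, after protonolysis, releases hydroxy acid 5 and the divalent palladium catalyst. In the acidic fluoroalcohol the secondary hydroxyl of 5 adds to the neighbouring carboxyl carbon with loss of water, a 6-exo-trig lactonisation that closes ring B. The closest known reaction type is the Pd(OAc)2/mono-N-protected amino acid catalysed ortho C–H alkylation of benzoic acids with terminal epoxides, which gives 3-substituted 3,4-dihydroisocoumarins. No stereocenter is created: the C–O bond at the methyl-bearing carbon is never broken, so C3 of 6 keeps the (R) configuration of 4. The step needs site selectivity, secured because C2 carries a benzyloxy group and C6 is the only ortho C–H (which also rules out double alkylation), and regioselective epoxide opening, secured by SN2 attack at the less hindered carbon.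

Step 4
Reactants: 6 (3R)-6,8-bis(benzyloxy)-3-methylisochroman-1-one
Product: 8 allyl 2,4-bis(benzyloxy)-6-[(2R)-2-hydroxypropyl]benzoate, via potassium hydroxy carboxylate 7 (not isolated)
Conditions: KOH (1.05 equiv), THF/H2O, 50 °C; evaporate to dryness; allyl bromide, DMF, 0 °C → rt
Reagents that add atoms: potassium hydroxide, [K+].[OH-]; allyl bromide, C=CCBr
Why: Saponification opens the lactone at the acyl carbon and the dry potassium carboxylate is O-alkylated by allyl bromide (SN2) without acidification, so the hydroxy acid cannot reclose and the carbinol stereocenter is not touched.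

Step 5
Reactants: 9 dimethyl (R)-malate
Product: 10 methyl (3R)-3,4-dihydroxybutanoate
Conditions: BH3·SMe2 (1.05 equiv), NaBH4 (5 mol %), THF, 0 °C → rt; MeOH quench
Reagents that add atoms: none
Why: Hydroxyl-directed chemoselective borane reduction delivers hydride through a five-membered alkoxyborane chelate only to the ester next to the free hydroxyl, leaving the other ester and the stereocenter unchanged.

Step 6
Reactants: 10 methyl (3R)-3,4-dihydroxybutanoate
Product: 11 methyl (3R)-3,4-bis(benzyloxy)butanoate
Conditions: benzyl 2,2,2-trichloroacetimidate (2.6 equiv), TfOH (cat.), CH2Cl2/cyclohexane, 0 °C → rt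
Reagents that add atoms: benzyl 2,2,2-trichloroacetimidate, ClC(Cl)(Cl)C(=N)OCc1ccccc1
Why: Acid-catalysed O-benzylation with the trichloroacetimidate etherifies both hydroxyls without the base that would cause β-elimination or retro-aldol cleavage, and the primary hydroxyl should react first, which blocks γ-lactonisation.

Step 7
Reactants: 11 methyl (3R)-3,4-bis(benzyloxy)butanoate
Product: 12 (3R)-3,4-bis(benzyloxy)butanoic acid
Conditions: LiOH, THF/H2O, 0 °C → rt; then aq. HCl to pH 3
Reagents that add atoms: lithium hydroxide, [Li+].[OH-]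
Why: Saponification with LiOH at low temperature hydrolyses the methyl ester under conditions mild enough to avoid E1cB loss of the β-benzyloxy group.

Step 8
Reactants: 13 (R)-3-hydroxybutanoic acid
Product: 14 allyl (3R)-3-hydroxybutanoate
Conditions: allyl bromide, KHCO3, DMF, rt
Reagents that add atoms: allyl bromide, C=CCBr
Why: SN2 O-alkylation of the carboxylate under KHCO3, a base too weak to deprotonate the secondary alcohol, gives the ester with the stereocenter untouched.

Step 9
Reactants: 12 (3R)-3,4-bis(benzyloxy)butanoic acid; 14 allyl (3R)-3-hydroxybutanoate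
Product: 15 allyl (3R)-3-{[(3R)-3,4-bis(benzyloxy)butanoyl]oxy}butanoate
Conditions: DIC, DMAP (cat.), CH2Cl2, 0 °C → rt
Reagents that add atoms: none
Why: Steglich esterification acylates the secondary hydroxyl at oxygen, so the carbinol configuration is retained.

Step 10
Reactants: 15 allyl (3R)-3-{[(3R)-3,4-bis(benzyloxy)butanoyl]oxy}butanoate
Product: 16 (3R)-3-{[(3R)-3,4-bis(benzyloxy)butanoyl]oxy}butanoic acid
Conditions: Pd(PPh3)4 (cat.), morpholine, THF, rt; dilute acid wash
Reagents that add atoms: none
Why: Tsuji–Trost deallylation, in which zerovalent palladium ionises the allyl ester to a π-allyl complex that morpholine captures, frees the acid without touching the inner ester or the benzyl ethers.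

Step 11
Reactants: 8 allyl 2,4-bis(benzyloxy)-6-[(2R)-2-hydroxypropyl]benzoate; 16 (3R)-3-{[(3R)-3,4-bis(benzyloxy)butanoyl]oxy}butanoic acid
Product: 17 allyl 2,4-bis(benzyloxy)-6-{(2R)-2-[((3R)-3-{[(3R)-3,4-bis(benzyloxy)butanoyl]oxy}butanoyl)oxy]propyl}benzoate
Conditions: DIC, DMAP (cat.), CH2Cl2, 0 °C
Reagents that add atoms: none
Why: Steglich esterification of the secondary carbinol proceeds at oxygen with retention, and the flanked allyl benzoate should be slow to relactonise under these near-neutral, cold conditions.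

Step 12
Reactants: 17 allyl 2,4-bis(benzyloxy)-6-{(2R)-2-[((3R)-3-{[(3R)-3,4-bis(benzyloxy)butanoyl]oxy}butanoyl)oxy]propyl}benzoate
Product: 18 2,4-bis(benzyloxy)-6-{(2R)-2-[((3R)-3-{[(3R)-3,4-bis(benzyloxy)butanoyl]oxy}butanoyl)oxy]propyl}benzoic acid
Conditions: Pd(PPh3)4 (cat.), morpholine, THF, rt; dilute acid wash
Reagents that add atoms: none
Why: Tsuji–Trost deallylation with zerovalent palladium is specific for the allyl ester, so the two alkyl esters and four benzyl ethers remain, and the acylated carbinol can no longer lactonise.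

Step 13
Reactants: 13 (R)-3-hydroxybutanoic acid
Product: 19 benzyl (3R)-3-hydroxybutanoate
Conditions: BnBr, KHCO3, DMF, rt
Reagents that add atoms: benzyl bromide, BrCc1ccccc1
Why: SN2 O-alkylation of the carboxylate by benzyl bromide under a weak base leaves the hydroxyl and its stereocenter unchanged.

Step 14
Reactants: 18 2,4-bis(benzyloxy)-6-{(2R)-2-[((3R)-3-{[(3R)-3,4-bis(benzyloxy)butanoyl]oxy}butanoyl)oxy]propyl}benzoic acid; 19 benzyl (3R)-3-hydroxybutanoate
Product: 20 benzyl (3S)-3-[(2,4-bis(benzyloxy)-6-{(2R)-2-[((3R)-3-{[(3R)-3,4-bis(benzyloxy)butanoyl]oxy}butanoyl)oxy]propyl}benzoyl)oxy]butanoate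
Conditions: PPh3, DIAD, toluene/THF, 0 °C → rt
Reagents that add atoms: none
Why: In the Mitsunobu esterification the hydroxyl of 19 becomes an alkoxyphosphonium leaving group and is displaced by the carboxylate of 18 in an SN2 step with inversion, which sets the (S) centre and avoids acyl activation of the hindered 2,6-disubstituted acid.

Step 15
Reactants: 20 benzyl (3S)-3-[(2,4-bis(benzyloxy)-6-{(2R)-2-[((3R)-3-{[(3R)-3,4-bis(benzyloxy)butanoyl]oxy}butanoyl)oxy]propyl}benzoyl)oxy]butanoate
Product: 21 target
Conditions: H2 (1 atm), Pd/C (10 wt % Pd), EtOAc, rt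
Reagents that add atoms: none
Why: Catalytic hydrogenolysis cleaves the two aryl benzyl ethers, the two alkyl benzyl ethers and the benzyl ester under neutral conditions that leave the four alkyl and aryl ester links and all stereocenters untouched.

**Compound list**

1 | 2,4-dihydroxybenzoic acid | OC(=O)c1ccc(O)cc1O | starting material
2 | benzyl 2,4-bis(benzyloxy)benzoate | O=C(OCc1ccccc1)c1ccc(OCc2ccccc2)cc1OCc1ccccc1 | intermediate
3 | 2,4-bis(benzyloxy)benzoic acid | OC(=O)c1ccc(OCc2ccccc2)cc1OCc1ccccc1 | intermediate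
4 | (R)-propylene oxide | C[C@@H]1CO1 | starting material
5 | 2,4-bis(benzyloxy)-6-[(2R)-2-hydroxypropyl]benzoic acid | C[C@@H](O)Cc1cc(OCc2ccccc2)cc(OCc2ccccc2)c1C(=O)O | intermediate
6 | (3R)-6,8-bis(benzyloxy)-3-methylisochroman-1-one | C[C@@H]1Cc2cc(OCc3ccccc3)cc(OCc3ccccc3)c2C(=O)O1 | intermediate
7 | potassium 2,4-bis(benzyloxy)-6-[(2R)-2-hydroxypropyl]benzoate | C[C@@H](O)Cc1cc(OCc2ccccc2)cc(OCc2ccccc2)c1C(=O)[O-].[K+] | intermediate
8 | allyl 2,4-bis(benzyloxy)-6-[(2R)-2-hydroxypropyl]benzoate | C[C@@H](O)Cc1cc(OCc2ccccc2)cc(OCc2ccccc2)c1C(=O)OCC=C | intermediate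
9 | dimethyl (R)-malate | COC(=O)C[C@@H](O)C(=O)OC | starting material
10 | methyl (3R)-3,4-dihydroxybutanoate | COC(=O)C[C@@H](O)CO | intermediate
11 | methyl (3R)-3,4-bis(benzyloxy)butanoate | COC(=O)C[C@@H](OCc1ccccc1)COCc1ccccc1 | intermediate
12 | (3R)-3,4-bis(benzyloxy)butanoic acid | OC(=O)C[C@@H](OCc1ccccc1)COCc1ccccc1 | intermediate
13 | (R)-3-hydroxybutanoic acid | C[C@@H](O)CC(=O)O | starting material
14 | allyl (3R)-3-hydroxybutanoate | C[C@@H](O)CC(=O)OCC=C | intermediate
15 | allyl (3R)-3-{[(3R)-3,4-bis(benzyloxy)butanoyl]oxy}butanoate | C[C@H](CC(=O)OCC=C)OC(=O)C[C@@H](OCc1ccccc1)COCc1ccccc1 | intermediate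
16 | (3R)-3-{[(3R)-3,4-bis(benzyloxy)butanoyl]oxy}butanoic acid | C[C@H](CC(=O)O)OC(=O)C[C@@H](OCc1ccccc1)COCc1ccccc1 | intermediate
17 | allyl 2,4-bis(benzyloxy)-6-{(2R)-2-[((3R)-3-{[(3R)-3,4-bis(benzyloxy)butanoyl]oxy}butanoyl)oxy]propyl}benzoate | C[C@H](CC(=O)O[C@H](C)Cc1cc(OCc2ccccc2)cc(OCc2ccccc2)c1C(=O)OCC=C)OC(=O)C[C@@H](OCc1ccccc1)COCc1ccccc1 | intermediate
18 | 2,4-bis(benzyloxy)-6-{(2R)-2-[((3R)-3-{[(3R)-3,4-bis(benzyloxy)butanoyl]oxy}butanoyl)oxy]propyl}benzoic acid | C[C@H](CC(=O)O[C@H](C)Cc1cc(OCc2ccccc2)cc(OCc2ccccc2)c1C(=O)O)OC(=O)C[C@@H](OCc1ccccc1)COCc1ccccc1 | intermediate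
19 | benzyl (3R)-3-hydroxybutanoate | C[C@@H](O)CC(=O)OCc1ccccc1 | intermediate
20 | benzyl (3S)-3-[(2,4-bis(benzyloxy)-6-{(2R)-2-[((3R)-3-{[(3R)-3,4-bis(benzyloxy)butanoyl]oxy}butanoyl)oxy]propyl}benzoyl)oxy]butanoate | C[C@H](CC(=O)O[C@H](C)Cc1cc(OCc2ccccc2)cc(OCc2ccccc2)c1C(=O)O[C@@H](C)CC(=O)OCc1ccccc1)OC(=O)C[C@@H](OCc1ccccc1)COCc1ccccc1 | intermediate
21 | (3S)-3-[(2,4-dihydroxy-6-{(2R)-2-[((3R)-3-{[(3R)-3,4-dihydroxybutanoyl]oxy}butanoyl)oxy]propyl}benzoyl)oxy]butanoic acid | C[C@H](CC(=O)O[C@H](C)Cc1cc(O)cc(O)c1C(=O)O[C@@H](C)CC(=O)O)OC(=O)C[C@@H](O)CO | target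

**Step count and risks**

Total step count: 15.
Longest linear sequence: 9 steps, from dimethyl (R)-malate 9 (steps 5, 6, 7, 9, 10, 11, 12, 14, 15). The arene line from 1 runs 8 steps.

Steps most likely to fail:

1. Step 3. Palladation of the electron-rich, doubly benzyloxylated acid may be slow. The volatile epoxide may be consumed by solvolysis in the fluoroalcohol before it is captured. Protodecarboxylation of the dialkoxybenzoic acid may compete on heating. The fallback builds the lactone carbonyl last and sets out from 4. Commercial 1,3-bis(benzyloxy)-5-bromobenzene is converted with Mg in THF into [3,5-bis(benzyloxy)phenyl]magnesium bromide F1. Under CuI catalysis at −30 °C this opens 4 at CH2 to give (2R)-1-[3,5-bis(benzyloxy)phenyl]propan-2-ol F2. NBS in MeCN should brominate the ring position between the side chain and a benzyloxy group, giving (2R)-1-[3,5-bis(benzyloxy)-2-bromophenyl]propan-2-ol F3. Palladium-catalysed carbonylative lactonisation (CO, Pd(OAc)2, Xantphos, K2CO3, toluene, 90 °C) then closes ring B and comes back to the route at 6.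

2. Step 4. The freed secondary hydroxyl may attack the neighbouring allyl ester and close back to the lactone with loss of allyl alcohol, during alkylation, work-up or the DMAP-catalysed acylation of step 11. The fallback masks the carbinol and changes the order of esterification; it sets out from 6. The lactone is opened with KOH as before, and both oxygens are silylated (TBSCl, imidazole, DMF) to give tert-butyldimethylsilyl 2,4-bis(benzyloxy)-6-[(2R)-2-(tert-butyldimethylsilyloxy)propyl]benzoate F4. The silyl ester alone is hydrolysed (K2CO3, MeOH/THF/H2O) to 2,4-bis(benzyloxy)-6-[(2R)-2-(tert-butyldimethylsilyloxy)propyl]benzoic acid F5. Mitsunobu esterification with 19 (PPh3, DIAD) gives benzyl (3S)-3-({2,4-bis(benzyloxy)-6-[(2R)-2-(tert-butyldimethylsilyloxy)propyl]benzoyl}oxy)butanoate F6. HF·pyridine in THF frees the carbinol next to a now more hindered secondary-alkyl benzoate, giving benzyl (3S)-3-({2,4-bis(benzyloxy)-6-[(2R)-2-hydroxypropyl]benzoyl}oxy)butanoate F7. Steglich acylation with 16 (DIC, DMAP) comes back to the route at 20, bypassing 8, 17 and 18.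

3. Step 14. The phosphonium-activated β-hydroxy ester may undergo β-elimination to the crotonate faster than it is displaced, and capture by the flanked carboxylate may be slow. The fallback forms the ester by acyl transfer with retention and sets out from 18. 1-Chloro-N,N,2-trimethylprop-1-en-1-amine in CH2Cl2 converts the acid under neutral conditions into 2,4-bis(benzyloxy)-6-{(2R)-2-[((3R)-3-{[(3R)-3,4-bis(benzyloxy)butanoyl]oxy}butanoyl)oxy]propyl}benzoyl chloride F8. This acylates benzyl (3S)-3-hydroxybutanoate F9 (pyridine, DMAP, CH2Cl2, 40 °C), which is prepared from commercial (S)-3-hydroxybutanoic acid with BnBr and KHCO3 in DMF as in step 13. Because the alcohol already has the (S) configuration and reacts at oxygen, the fallback comes back to the route at 20.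

**Further compounds**

F1 | step 3 | [3,5-bis(benzyloxy)phenyl]magnesium bromide | Br[Mg]c1cc(OCc2ccccc2)cc(OCc2ccccc2)c1
F2 | step 3 | (2R)-1-[3,5-bis(benzyloxy)phenyl]propan-2-ol | C[C@@H](O)Cc1cc(OCc2ccccc2)cc(OCc2ccccc2)c1
F3 | step 3 | (2R)-1-[3,5-bis(benzyloxy)-2-bromophenyl]propan-2-ol | C[C@@H](O)Cc1cc(OCc2ccccc2)cc(OCc2ccccc2)c1Br
F4 | step 4 | tert-butyldimethylsilyl 2,4-bis(benzyloxy)-6-[(2R)-2-(tert-butyldimethylsilyloxy)propyl]benzoate | C[C@@H](O[Si](C)(C)C(C)(C)C)Cc1cc(OCc2ccccc2)cc(OCc2ccccc2)c1C(=O)O[Si](C)(C)C(C)(C)C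
F5 | step 4 | 2,4-bis(benzyloxy)-6-[(2R)-2-(tert-butyldimethylsilyloxy)propyl]benzoic acid | C[C@@H](O[Si](C)(C)C(C)(C)C)Cc1cc(OCc2ccccc2)cc(OCc2ccccc2)c1C(=O)O
F6 | step 4 | benzyl (3S)-3-({2,4-bis(benzyloxy)-6-[(2R)-2-(tert-butyldimethylsilyloxy)propyl]benzoyl}oxy)butanoate | C[C@@H](O[Si](C)(C)C(C)(C)C)Cc1cc(OCc2ccccc2)cc(OCc2ccccc2)c1C(=O)O[C@@H](C)CC(=O)OCc1ccccc1
F7 | step 4 | benzyl (3S)-3-({2,4-bis(benzyloxy)-6-[(2R)-2-hydroxypropyl]benzoyl}oxy)butanoate | C[C@@H](O)Cc1cc(OCc2ccccc2)cc(OCc2ccccc2)c1C(=O)O[C@@H](C)CC(=O)OCc1ccccc1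
F8 | step 14 | 2,4-bis(benzyloxy)-6-{(2R)-2-[((3R)-3-{[(3R)-3,4-bis(benzyloxy)butanoyl]oxy}butanoyl)oxy]propyl}benzoyl chloride | C[C@H](CC(=O)O[C@H](C)Cc1cc(OCc2ccccc2)cc(OCc2ccccc2)c1C(Cl)=O)OC(=O)C[C@@H](OCc1ccccc1)COCc1ccccc1
F9 | step 14 | benzyl (3S)-3-hydroxybutanoate | C[C@H](O)CC(=O)OCc1ccccc1
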